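**Plan**

- Retrosynthesis: the methylene bridge is cut first at C8–CH2 (ring B side), giving an 8-(dimethylaminomethyl)chromanone and the chiral ring A ketone. The pyranone ring C is then opened at O1–C8a and C3–C4 in one stroke, leaving a chlorinated ring B aldehyde and a three-atom O–C(CH3)2–CH2 unit.
- Enabling feature: C8a, which carries O1, lies between C4a (side chain) and C8. C8 is the only ring B carbon open to electrophilic substitution (ortho to O7, para to O5) and sits next to O7. A chlorine placed at C8 can therefore be turned into a C8–C8a aryne that O7 polarizes towards attack at C8a, so the C8–Cl becomes the O1–C8a bond (cine substitution) and C8–H is left free for the bridge.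
- Forward order: ring B is bought as an aldehyde, chlorinated and protected. LiCH2C(CH3)2OLi (an isobutylene oxide equivalent with reversed polarity) forms C3–C4, and the same pot closes ring C through the aryne. C4 is carried as the carbinol so that no retro-aldol is possible, then oxidized. Deprotection and a Mannich reaction follow; ring A is made in two steps and the halves are joined last at the CH2.
- Stereochemistry: the only stereocentre (R, α to the ring A ketone) is bought with (R)-2-methylbutanoic acid and carried through three mild steps. The C4 carbinol centre of step 3 is racemic and is erased in step 4.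

Key step: step 3

Assumption: chromanone numbering (O1, C2, C3, C4, C4a, C5–C8, C8a) is used for rings B and C, and ring A is numbered C1′ (acyl), C2′ (OH), C3′ (CH3), C4′ (OCH3), C5′ (bridge), C6′ (OH). (R)-2-Methylbutanoic acid is taken as a purchasable enantiopure compound.

**Route**

Step 1
Reactants: 1 2,4-dihydroxy-3-methylbenzaldehyde
Product: 2 5-chloro-2,4-dihydroxy-3-methylbenzaldehyde
Conditions: N-chlorosuccinimide, MeCN, 0 °C → rt
Reagents that add atoms: N-chlorosuccinimide, O=C1CCC(=O)N1Cl
Why: Electrophilic aromatic chlorination should go to C5 of the aldehyde (the future C8), the only free position that is ortho to one hydroxyl, para to the other and meta to the formyl group.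

Step 2
Reactants: 2 5-chloro-2,4-dihydroxy-3-methylbenzaldehyde
Product: 3 5-chloro-2,4-bis(methoxymethoxy)-3-methylbenzaldehyde
Conditions: NaH, MOMCl, DMF, 0 °C → rt
Reagents that add atoms: chloromethyl methyl ether, COCCl
Why: Williamson-type O-alkylation masks both phenols as acetals that tolerate organolithium and lithium amide bases and cannot migrate to a neighbouring aryl anion.

Step 3
Reactants: 3 5-chloro-2,4-bis(methoxymethoxy)-3-methylbenzaldehyde; 4 1-chloro-2-methylpropan-2-ol
Product: 9 5,7-bis(methoxymethoxy)-2,2,6-trimethylchroman-4-ol (racemic), via dilithio reagent 5 (not isolated), via dilithium diolate 6 (not isolated), via aryne 7 (not isolated), via 8-lithiochromanolate 8 (not isolated)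
Conditions: 4, n-BuLi then lithium naphthalenide (LiC10H8), THF, −78 °C; add 3, −78 °C; LiTMP (lithium 2,2,6,6-tetramethylpiperidide), −78 °C → rt; aq NH4Cl
Reagents that add atoms: none
Why: Chlorine–lithium exchange on the lithium alkoxide of 4 turns the normally electrophilic CH2 of an isobutylene oxide equivalent into a carbanion (polarity reversal), and 5 adds to aldehyde 3 to form C3–C4 as the diolate 6, which has no carbonyl group and so cannot lose acetone by retro-aldol cleavage or enolize under the strongly basic conditions that follow. LiTMP then removes the only aromatic hydrogen (C8a–H, ortho to chlorine), LiCl is lost to give the C8–C8a aryne 7, and the tertiary alkoxide adds to C8a to form O1–C8a by net cine substitution; the closest known reaction types are the addition of β-oxido organolithiums to aldehydes and the benzyne cyclization of tethered alkoxides to chromans. Ring C closes in the 6-exo-dig mode onto the proximal aryne carbon, helped by the gem-dimethyl group. The regioselectivity needed (oxygen to C8a, not C8) is secured twice: attack at C8 would give a seven-membered ring, and the C7 methoxymethoxy group polarizes the aryne so that the nucleophile enters meta to it and the carbanion develops at C8, ortho to oxygen. The C4 carbinol centre forms without control as a racemate and is erased in step 4, and the C8 aryl anion 8 is protonated on work-up, which leaves C8 free for the bridge.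

Step 4
Reactants: 9 5,7-bis(methoxymethoxy)-2,2,6-trimethylchroman-4-ol
Product: 10 5,7-bis(methoxymethoxy)-2,2,6-trimethylchroman-4-one
Conditions: Dess–Martin periodinane, CH2Cl2, rt
Reagents that add atoms: none
Why: Dess–Martin oxidation of the secondary benzylic alcohol should restore the C4 ketone under near-neutral conditions that leave the acetals and the electron-rich arene untouched.

Step 5
Reactants: 10 5,7-bis(methoxymethoxy)-2,2,6-trimethylchroman-4-one
Product: 11 5,7-dihydroxy-2,2,6-trimethylchroman-4-one
Conditions: HCl (3 M aq), MeOH, 40 °C
Reagents that add atoms: none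
Why: Acid-catalysed acetal exchange with methanol removes both MOM groups under conditions too mild to open ring C, so the 6-methyl/8-methyl regiochemistry fixed in step 3 should not scramble (no Wessely–Moser-type isomerization).

Step 6
Reactants: 11 5,7-dihydroxy-2,2,6-trimethylchroman-4-one
Product: 12 8-[(dimethylamino)methyl]-5,7-dihydroxy-2,2,6-trimethylchroman-4-one
Conditions: dimethylmethyleneammonium iodide (CH2=NMe2 I), Et3N, CH2Cl2, 0 °C → rt
Reagents that add atoms: dimethylmethyleneammonium iodide, C=[N+](C)C.[I-]
Why: The phenolic Mannich reaction with the preformed iminium salt should take place at C8, the only unsubstituted ring carbon, which is ortho to the C7 hydroxyl and para to the C5 hydroxyl.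

Step 7
Reactants: 13 (R)-2-methylbutanoic acid; 14 2,4,6-trihydroxytoluene
Product: 16 (R)-2-methyl-1-(2,4,6-trihydroxy-3-methylphenyl)butan-1-one, via acid chloride 15 (not isolated)
Conditions: (COCl)2, cat. DMF, CH2Cl2, 0 °C → rt; then 14, AlCl3, PhNO2/CH2Cl2, 0 °C → rt
Reagents that add atoms: none
Why: Friedel–Crafts C-acylation of the symmetrical triol can occur only at its two equivalent free positions, and at low temperature the α-stereocentre of the acid should be carried over unchanged.

Step 8
Reactants: 16 (R)-2-methyl-1-(2,4,6-trihydroxy-3-methylphenyl)butan-1-one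
Product: 17 (R)-1-(2,6-dihydroxy-4-methoxy-3-methylphenyl)-2-methylbutan-1-one
Conditions: Me2SO4 (1 equiv), K2CO3 (1 equiv), acetone, rt
Reagents that add atoms: dimethyl sulfate, COS(=O)(=O)OC
Why: The C4′ hydroxyl para to the ketone is the most acidic and the only one not held in a hydrogen bond to the carbonyl, so one equivalent of dimethyl sulfate with weak base should methylate it selectively (aspidinol-type partial methylation).

Step 9
Reactants: 12 8-[(dimethylamino)methyl]-5,7-dihydroxy-2,2,6-trimethylchroman-4-one; 17 (R)-1-(2,6-dihydroxy-4-methoxy-3-methylphenyl)-2-methylbutan-1-one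
Product: 19 (R)-1-[2,6-dihydroxy-4-methoxy-3-methyl-5-[(5,7-dihydroxy-2,2,6-trimethyl-4-oxochroman-8-yl)methyl]phenyl]-2-methylbutan-1-one (CNP0303209.1), via quinone methide 18 (not isolated)
Conditions: 12 (1.1 equiv), dioxane, 100 °C, N2 stream
Reagents that add atoms: none
Why: Heating the phenolic Mannich base should expel dimethylamine to give the ortho-quinone methide 18, which is captured in a Michael-type C-alkylation by C5′ of 17, its only free ring position, and re-aromatization gives the diarylmethane without touching the stereocentre.

**Compound list**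

1 | 2,4-dihydroxy-3-methylbenzaldehyde | O=Cc1ccc(O)c(C)c1O | starting material
2 | 5-chloro-2,4-dihydroxy-3-methylbenzaldehyde | O=Cc1cc(Cl)c(O)c(C)c1O | intermediate
3 | 5-chloro-2,4-bis(methoxymethoxy)-3-methylbenzaldehyde | O=Cc1cc(Cl)c(OCOC)c(C)c1OCOC | intermediate
4 | 1-chloro-2-methylpropan-2-ol | CC(C)(O)CCl | starting material
5 | lithium 1-lithio-2-methylpropan-2-olate | [Li]CC(C)(C)O[Li] | intermediate
6 | dilithium 1-[5-chloro-2,4-bis(methoxymethoxy)-3-methylphenyl]-3-methylbutane-1,3-diolate (racemic) | [Li]OC(CC(C)(C)O[Li])c1cc(Cl)c(OCOC)c(C)c1OCOC | intermediate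
7 | dilithium 1-[5,6-didehydro-2,4-bis(methoxymethoxy)-3-methylphenyl]-3-methylbutane-1,3-diolate (C8–C8a aryne, racemic) | [Li]OC(CC(C)(C)O[Li])C1=C(OCOC)C(C)=C(OCOC)C#C1 | intermediate
8 | lithium 8-lithio-5,7-bis(methoxymethoxy)-2,2,6-trimethylchroman-4-olate (racemic) | [Li]OC1CC(C)(C)Oc2c([Li])c(OCOC)c(C)c(OCOC)c12 | intermediate
9 | 5,7-bis(methoxymethoxy)-2,2,6-trimethylchroman-4-ol (racemic) | OC1CC(C)(C)Oc2cc(OCOC)c(C)c(OCOC)c12 | intermediate
10 | 5,7-bis(methoxymethoxy)-2,2,6-trimethylchroman-4-one | O=C1CC(C)(C)Oc2cc(OCOC)c(C)c(OCOC)c12 | intermediate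
11 | 5,7-dihydroxy-2,2,6-trimethylchroman-4-one | O=C1CC(C)(C)Oc2cc(O)c(C)c(O)c12 | intermediate
12 | 8-[(dimethylamino)methyl]-5,7-dihydroxy-2,2,6-trimethylchroman-4-one | CN(C)Cc1c(O)c(C)c(O)c2C(=O)CC(C)(C)Oc12 | intermediate
13 | (R)-2-methylbutanoic acid | CC[C@@H](C)C(=O)O | starting material
14 | 2,4,6-trihydroxytoluene (2-methylbenzene-1,3,5-triol) | Cc1c(O)cc(O)cc1O | starting material
15 | (R)-2-methylbutanoyl chloride | CC[C@@H](C)C(=O)Cl | intermediate
16 | (R)-2-methyl-1-(2,4,6-trihydroxy-3-methylphenyl)butan-1-one | CC[C@@H](C)C(=O)c1c(O)c(C)c(O)cc1O | intermediate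
17 | (R)-1-(2,6-dihydroxy-4-methoxy-3-methylphenyl)-2-methylbutan-1-one | CC[C@@H](C)C(=O)c1c(O)c(C)c(OC)cc1O | intermediate
18 | 5-hydroxy-2,2,6-trimethyl-8-methylidene-2,3-dihydrochromene-4,7(8H)-dione | C=C1C(=O)C(C)=C(O)C2=C1OC(C)(C)CC2=O | intermediate
19 | (R)-1-[2,6-dihydroxy-4-methoxy-3-methyl-5-[(5,7-dihydroxy-2,2,6-trimethyl-4-oxochroman-8-yl)methyl]phenyl]-2-methylbutan-1-one | CC[C@@H](C)C(=O)c1c(O)c(C)c(OC)c(Cc2c(O)c(C)c(O)c3c2OC(C)(C)CC3=O)c1O | target

**Step count and risks**

Total steps: 9. Longest linear sequence: 7 (steps 1–6 and 9).

Steps most likely to fail: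

1. Step 3. The one-pot sequence may break down at the organometallic stage: electron transfer from naphthalenide-derived species to the aryl chloride would strip the chlorine before the aryne can form, or the dilithio reagent may undergo β-elimination before it adds. Fallback: the same carbon skeleton would be assembled with normal polarity, setting out from 3. Aldol addition of the lithium enolate of ethyl acetate (LiN(i-Pr)2, THF, −78 °C) should give ethyl 3-[5-chloro-2,4-bis(methoxymethoxy)-3-methylphenyl]-3-hydroxypropanoate F1. Excess MeMgBr should convert the ester into 1-[5-chloro-2,4-bis(methoxymethoxy)-3-methylphenyl]-3-methylbutane-1,3-diol F2. Treatment of F2 with LiTMP in THF (−78 °C → rt) should then close ring C through the same aryne as a separate step, and the route is rejoined at 9.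

2. Step 9. The aminomethyl or methylene unit may be exchanged between the two phenols (retro-Mannich reaction, ipso attack on the product), which would give symmetrical dimers, or the quinone methide may dimerize before it is trapped. Fallback: setting out from 11 and 17, the two phenols would be condensed directly with one equivalent of aqueous formaldehyde in dilute aqueous KOH at 0 °C for a few minutes, the classical three-component bridging of aspidinol-type ketones. Acidification and chromatographic separation from the two symmetrical dimers should arrive at 19.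

3. Step 7. Optical purity may erode through enolization or ketene formation of the acyl chloride–AlCl3 complex, and the triol may be acylated twice. Fallback: setting out from 14 and 13, the triol would be protected with MOMCl and i-Pr2NEt as 1,3,5-tris(methoxymethoxy)-2-methylbenzene F3, and the acid converted (via 15, MeNHOMe·HCl, Et3N) into (R)-N-methoxy-N,2-dimethylbutanamide F4. Lithiation of F3 between two acetal oxygens (n-BuLi, THF, 0 °C) and addition to F4 at −78 °C should give (R)-2-methyl-1-[2,4,6-tris(methoxymethoxy)-3-methylphenyl]butan-1-one F5 without exposing the stereocentre to a Lewis acid. HCl in MeOH should then remove the acetals and return the route to 16.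

**Further compounds**

F1 | step 3 | ethyl 3-[5-chloro-2,4-bis(methoxymethoxy)-3-methylphenyl]-3-hydroxypropanoate (racemic) | CCOC(=O)CC(O)c1cc(Cl)c(OCOC)c(C)c1OCOC
F2 | step 3 | 1-[5-chloro-2,4-bis(methoxymethoxy)-3-methylphenyl]-3-methylbutane-1,3-diol (racemic) | CC(C)(O)CC(O)c1cc(Cl)c(OCOC)c(C)c1OCOC
F0 | step 9 | none | none
F3 | step 7 | 1,3,5-tris(methoxymethoxy)-2-methylbenzene | COCOc1cc(OCOC)c(C)c(OCOC)c1
F4 | step 7 | (R)-N-methoxy-N,2-dimethylbutanamide | CC[C@@H](C)C(=O)N(C)OC
F5 | step 7 | (R)-2-methyl-1-[2,4,6-tris(methoxymethoxy)-3-methylphenyl]butan-1-one | CC[C@@H](C)C(=O)c1c(OCOC)c(C)c(OCOC)cc1OCOC
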